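A charge of 0.1 mol% puts c(free catalyst) at 4.70 × 10⁻⁵ M, and the next plate has to choose how far to raise that charge and how far to raise the heat.

    reagent + free catalyst ⇌ catalyst intermediate A (K1 = 11 L mol⁻¹, k1 = 376 L mol⁻¹ s⁻¹, Ea1 = 44.0 kJ mol⁻¹, ΔH1 = −10.0 kJ mol⁻¹)
    substrate + catalyst intermediate A ⇌ catalyst intermediate B (K2 = 36.7 L mol⁻¹, k2 = 468 L mol⁻¹ s⁻¹, Ea2 = 38.0 kJ mol⁻¹, ΔH2 = 0 kJ mol⁻¹)
    catalyst intermediate B ⇌ released group + catalyst intermediate C (K3 = 0.0354 M, k3 = 20.2 s⁻¹, Ea3 = 91.0 kJ mol⁻¹, ΔH3 = −56.0 kJ mol⁻¹)
    catalyst intermediate C → free catalyst + target (k4 = 5.59 s⁻¹, Ea4 = 76.0 kJ mol⁻¹)
    2 catalyst intermediate A → spent catalyst (k5 = 3700 L mol⁻¹ s⁻¹, Ea5 = 17.0 kJ mol⁻¹)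
    substrate + released group → side product (k6 = 0.790 L mol⁻¹ s⁻¹, Ea6 = 74.0 kJ mol⁻¹)
    (constants at 100 °C)

| flask | substrate | reagent | free catalyst | temperature | time |
|---|---|---|---|---|---|
| blue | 0.047 M | 1.10 equiv | 0.1 mol% | 115 °C | 2.5 min |
| teal | 0.047 M | 1.10 equiv | 0.1 mol% | 100 °C | 2.5 min |
| ochre | 0.047 M | 1.10 equiv | 0.1 mol% | 85 °C | 2.5 min |

* which flask leads in amount of target, in percent of the substrate charged ("all alike" within 1.5 percentage points) (blue / teal / ochre / all alike)
* how much target is there at the end, in percent of the substrate charged: blue
* how much target is there at the end, in percent of the substrate charged: teal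
* how much target is there at the end, in percent of the substrate charged: ochre

- where a step has two of a species, its rate is k times that concentration squared, and two are used at each turn
- the constants hold at 100 °C; other temperatures follow from the activation energies and enthalpies

Teal stands at the reference temperature, so its constants apply as given. By hand, with c(substrate) at 0.047 M, c(reagent) at 0.0517 M and no released group yet, one catalyst round is a chain of dwell times. Catalyst intermediate C waits 0.179 s and catalyst intermediate B waits 0.0495 s. With returns counted, catalyst intermediate A waits 0.0742 s and free catalyst waits 0.182 s. A round therefore lasts 0.484 s, and catalyst intermediate A holds 15.3% of it.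

Catalyst intermediate A leaves in pairs, so working catalyst, meaning every form except spent catalyst, suffers a second-order loss and fades more slowly than an exponential. The catalyst clock, the time at which working catalyst has fallen to a fraction 0.5 of its charge, is one over two times the pairing constant, the squared share and the catalyst concentration: 2.04 min. The spent share at any time is that time over the sum of itself and the clock, which gives 55.0% at 2.5 min. Target, in percent of substrate, is load times clock over round, times the logarithm of one plus time over clock, which gives 20.2% for teal.

In this reckoning, load times clock stays the same when the load changes. A teal recipe with 4 times the load has a clock of 0.511 min, a spent share of 83.0% and target of 44.9%, which is less than proportion, a gain of 2.22 times. The next plate should carry that higher load in one row, with that gain read as a reckoning that holds c(substrate) at its charge and counts no released group. Temperature stays the other axis: the step that frees target has an activation energy of 76.0 kJ mol⁻¹ against 17.0 kJ mol⁻¹ for the pairing, so blue is expected ahead of teal and ochre. The hand reckoning goes no further than that order for those two flasks.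

The forecast also puts blue first, with 24% for blue and 8.5% for ochre, but it sets teal at 15% against the 20.2% reckoned here, holding that “the rise in turnover with temperature outweighs the only mildly faster deactivation”. The flasks give 26.7% in blue, 16.9% in teal and 8.38% in ochre, so blue leads, and teal stands below the hand figure.

Teal's clock of 2.04 min against a run of 2.5 min gives a reckoned spent share of 55.0%, and at 2.50 min teal holds 59.0% of its catalyst as spent catalyst, with 69.0% of its substrate still unbound. The neighbour, teal's recipe with 0.4 mol% of free catalyst, has its clock cut to 0.511 min and a reckoned spent share of 83.0%; at 2.50 min it holds 87.1% as spent catalyst and 45.5% of its substrate, and its target, reckoned at 44.9%, stands at 29.7%, a gain of 1.76 times over teal against the 2.22 reckoned.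

The constants used here stand for no real mixture, and the outcome is calculated.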